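The disconnection reads C7, the oxygenated quaternary carbon held between the C6 and C8 ketones of carbocycle A (C4a-C5-C6-C7-C8-C8a), as the terminus of an acyloin shift. Disconnecting C7-C8 pushes C7 and its methyl group out of ring A as an acetyl group on a (6S)-hydroxycyclopenta[c]pyranone. In the forward sense, one Lewis acid operation unveils the methylenepyran of ring B and moves acyl carbon C8 from C6 to the acetyl carbon. This enlarges ring A from five to six members, relays the C6 configuration to C7 and switches on the push-pull chromophore. The precursor is a masked 6-acetyl-6-hydroxy ketone built from cyclopentane-1,3-dione. Esterification and side-chain oxidation follow.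

Key step: step 7

Remark on locants: C1, O2, C3, C4, C4a, C5 to C8 and C8a are those of the isochromene core of the target. In the five-ring precursors the ring ketone carbon is already called C8 (IUPAC position 7), its neighbour C8a (IUPAC 7a), and the acetyl carbonyl carbon C7. The target stereocentre is (7R), with priorities O > C8 > C6 > CH3.

Remark on step 6: the sense of induction of the nickel catalyst on this β-diketone cannot be predicted with certainty. The ligand antipode that gives (6S) should be fixed in a pilot run. Cyclopentane-1,3-dione, (E)-pent-2-en-4-yn-1-ol and orsellinic acid are commercial.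

Step 1
Reactants: 1 cyclopentane-1,3-dione
Product: 2 2-chloro-5-oxocyclopent-1-ene-1-carbaldehyde
Conditions: POCl3, DMF, CH2Cl2, 0 °C to rt; then ice-water
Reagents that add atoms: N,N-dimethylformamide CN(C)C=O; phosphoryl chloride O=P(Cl)(Cl)Cl; water O
Why: Vilsmeier-Haack-Arnold chloroformylation, in which the enolised dione is C-formylated at C2 by the chloroiminium salt, the vinylogous amide oxygen is exchanged for chloride, and hydrolysis of the iminium ion gives the β-chloro-α-formyl enone without any stereocentre.

Step 2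
Reactants: 3 (E)-pent-2-en-4-yn-1-ol
Product: 4 tert-butyl(dimethyl)[(E)-pent-2-en-4-ynyloxy]silane
Conditions: TBSCl, imidazole, CH2Cl2, 0 °C to rt
Reagents that add atoms: tert-butyldimethylsilyl chloride CC(C)(C)[Si](C)(C)Cl
Why: Standard imidazole-mediated O-silylation of a primary allylic alcohol, which leaves the alkyne C-H and the E-alkene untouched.

Step 3
Reactants: 2 2-chloro-5-oxocyclopent-1-ene-1-carbaldehyde; 4 tert-butyl(dimethyl)[(E)-pent-2-en-4-ynyloxy]silane
Product: 5 2-[(E)-5-(tert-butyldimethylsilyloxy)pent-3-en-1-ynyl]-5-oxocyclopent-1-ene-1-carbaldehyde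
Conditions: Pd(PPh3)2Cl2 (2 mol%), CuI (4 mol%), Et3N, THF, 0 °C to rt
Reagents that add atoms: none
Why: Sonogashira coupling, in which the C-Cl bond of 2 is a doubly activated vinylogous acyl chloride that should add readily to zerovalent palladium while the E-alkene of 4 is not involved.

Step 4
Reactants: 5 2-[(E)-5-(tert-butyldimethylsilyloxy)pent-3-en-1-ynyl]-5-oxocyclopent-1-ene-1-carbaldehyde
Product: 6 1-methoxy-3-[(E)-3-(tert-butyldimethylsilyloxy)prop-1-enyl]-5,6-dihydro-1H-cyclopenta[c]pyran-7-one (racemic at C1)
Conditions: AgOTf (5 mol%), MeOH (10 equiv), CH2Cl2, 0 °C to rt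
Reagents that add atoms: methanol CO
Why: Silver-catalysed 6-endo-dig alkoxycyclisation of an alkynyl enal through its methyl hemiacetal (the isochromene acetal synthesis from ortho-alkynyl aldehydes), with the endo mode reinforced because the attacked alkyne carbon is the δ-position of the ynenone, and with C1 formed as a racemate that is erased in step 7.

Step 5
Reactants: 6 1-methoxy-3-[(E)-3-(tert-butyldimethylsilyloxy)prop-1-enyl]-5,6-dihydro-1H-cyclopenta[c]pyran-7-one
Product: 7 6-acetyl-1-methoxy-3-[(E)-3-(tert-butyldimethylsilyloxy)prop-1-enyl]-5,6-dihydro-1H-cyclopenta[c]pyran-7-one (β-diketone)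
Conditions: LiN(iPr)2 (2.2 equiv), THF, -78 °C; 1-acetylbenzotriazole, -78 to -40 °C; AcOH quench at -78 °C
Reagents that add atoms: 1-acetyl-1H-benzotriazole CC(=O)n1nnc2ccccc12
Why: Claisen-type C-acylation, in which the amide base removes the kinetic α′ proton at C6 (cross-conjugated enolate), N-acylbenzotriazoles acylate lithium enolates on carbon, and the second equivalent of base stores 7 as its diketonate, so that C6 stays configurationally labile.

Step 6
Reactants: 7 6-acetyl-1-methoxy-3-[(E)-3-(tert-butyldimethylsilyloxy)prop-1-enyl]-5,6-dihydro-1H-cyclopenta[c]pyran-7-one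
Product: 8 (6S)-6-acetyl-6-hydroxy-1-methoxy-3-[(E)-3-(tert-butyldimethylsilyloxy)prop-1-enyl]-5,6-dihydro-1H-cyclopenta[c]pyran-7-one (both C1 epimers)
Conditions: Ni(ClO4)2·6H2O (10 mol%), 4,6-dibenzofurandiyl-2,2'-bis(4-phenyloxazoline) (11 mol%, the ligand antipode that gives the (S)-ketol), 3-phenyl-2-(phenylsulfonyl)oxaziridine, 4 Å molecular sieves, CH2Cl2, 0 °C to rt
Reagents that add atoms: 3-phenyl-2-(phenylsulfonyl)-1,2-oxaziridine O=S(=O)(c1ccccc1)N1OC1c1ccccc1
Why: Catalytic asymmetric α-hydroxylation of a cyclic β-dicarbonyl compound, in which the divalent nickel complex binds 7 as a planar diketonate and the ligand leaves one face of C6 open to oxygen transfer from the oxaziridine, which sets C6 as (S) in both C1 epimers.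

Step 7
Reactants: 8 (6S)-6-acetyl-6-hydroxy-1-methoxy-3-[(E)-3-(tert-butyldimethylsilyloxy)prop-1-enyl]-5,6-dihydro-1H-cyclopenta[c]pyran-7-one
Product: 10 (7R)-7-hydroxy-7-methyl-3-[(E)-3-(tert-butyldimethylsilyloxy)prop-1-enyl]-6H-isochromene-6,8(7H)-dione, via methylenepyran ketol 9 (not isolated)
Conditions: Sc(OTf)3 (10 mol%), 4 Å molecular sieves, CH2Cl2, -20 °C to rt
Reagents that add atoms: none
Why: Sc(OTf)3 ionises the C1 acetal of either epimer of 8 to a pyrylium ion, loss of H5 (net loss of methanol) gives the 4-methylenepyran ketol 9, and the trivalent scandium then clamps O6 and the acetyl oxygen in a five-membered chelate in which the C6-C8 bond migrates to the acetyl carbon C7 while C6 becomes a ketone. The closest known reaction type is the acyloin (α-ketol) rearrangement with 1,2-acyl shift, known as the ring contraction of hop α-acids to iso-α-acids (run here in the opposite, ring-enlarging sense) and as the D-homo enlargement of 17-hydroxy-20-oxo steroids. No ring is closed by cyclisation: ring A grows from five members (C4a, C5, C6, C8, C8a) to six by insertion of C7 between C6 and C8, and ring B only shifts its double bonds. C7 is the only new stereocentre and is set by chirality transfer, because in the syn-periplanar chelate C8 faces one side of the acetyl C=O only and shifts suprafacially, so that (6S) gives (7R); the detour by acetyl shift to C8 followed by shift of C6 ends at the same (7R) alcohol. The step needs migration of acyl C8 in preference to vinyl C5 and no leak through the unchelated anti rotamer: all ketol isomers equilibrate and only 10 gains the vinylogous ester conjugation O2-C3=C4-C4a=C5-C6=O, which makes it the sink, while a bidentate Lewis acid in a non-coordinating solvent holds the chelate.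

Step 8
Reactants: 11 orsellinic acid (2,4-dihydroxy-6-methylbenzoic acid)
Product: 13 2,4-bis(tert-butyldimethylsilyloxy)-6-methylbenzoic acid, via trisilyl compound 12 (not isolated)
Conditions: TBSCl (3.5 equiv), imidazole, DMF, rt; then THF-AcOH-H2O, rt
Reagents that add atoms: tert-butyldimethylsilyl chloride CC(C)(C)[Si](C)(C)Cl
Why: Exhaustive silylation of both phenols and the acid followed by selective solvolysis of the far more labile silyl ester.

Step 9
Reactants: 10 (7R)-7-hydroxy-7-methyl-3-[(E)-3-(tert-butyldimethylsilyloxy)prop-1-enyl]-6H-isochromene-6,8(7H)-dione; 13 2,4-bis(tert-butyldimethylsilyloxy)-6-methylbenzoic acid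
Product: 15 (7R)-7-methyl-6,8-dioxo-3-[(E)-3-(tert-butyldimethylsilyloxy)prop-1-enyl]-7,8-dihydro-6H-isochromen-7-yl 2,4-bis(tert-butyldimethylsilyloxy)-6-methylbenzoate, via acid chloride 14 (not isolated)
Conditions: 13, 1-chloro-N,N,2-trimethylprop-1-en-1-amine, CH2Cl2, 0 °C; then 10, Et3N, DMAP, CH2Cl2, 0 °C to 40 °C
Reagents that add atoms: 1-chloro-N,N,2-trimethylprop-1-en-1-amine CC(C)=C(Cl)N(C)C (supplies the chlorine of 14; none of its atoms stays in 15)
Why: Neutral formation of the acid chloride keeps the aryl silyl ethers, and the DMAP-catalysed O-acylation of the tertiary alcohol leaves the C7-O bond and hence the (7R) configuration untouched while ending any further ketol equilibration.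

Step 10
Reactants: 15 (7R)-7-methyl-6,8-dioxo-3-[(E)-3-(tert-butyldimethylsilyloxy)prop-1-enyl]-7,8-dihydro-6H-isochromen-7-yl 2,4-bis(tert-butyldimethylsilyloxy)-6-methylbenzoate
Product: 16 (7R)-3-[(E)-3-hydroxyprop-1-enyl]-7-methyl-6,8-dioxo-7,8-dihydro-6H-isochromen-7-yl 2,4-dihydroxy-6-methylbenzoate
Conditions: HF·pyridine, THF-pyridine, 0 °C to rt
Reagents that add atoms: none
Why: Fluoride-driven cleavage of all three silyl ethers under buffered, non-nucleophilic conditions that should spare the ester, the pyran ring and C7.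

Step 11
Reactants: 16 (7R)-3-[(E)-3-hydroxyprop-1-enyl]-7-methyl-6,8-dioxo-7,8-dihydro-6H-isochromen-7-yl 2,4-dihydroxy-6-methylbenzoate
Product: 17 (7R)-7-methyl-6,8-dioxo-3-[(E)-3-oxoprop-1-enyl]-7,8-dihydro-6H-isochromen-7-yl 2,4-dihydroxy-6-methylbenzoate (target)
Conditions: activated MnO2 (excess), CH2Cl2, rt
Reagents that add atoms: none
Why: Chemoselective MnO2 oxidation of the primary allylic alcohol to the E-enal, with the ester-deactivated, hydrogen-bonded phenols and the alkene geometry expected to survive.

Compound list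
1 | cyclopentane-1,3-dione | O=C1CCC(=O)C1 | starting material
2 | 2-chloro-5-oxocyclopent-1-ene-1-carbaldehyde | O=CC1=C(Cl)CCC1=O | intermediate
3 | (E)-pent-2-en-4-yn-1-ol | C#C/C=C/CO | starting material
4 | tert-butyl(dimethyl)[(E)-pent-2-en-4-ynyloxy]silane | C#C/C=C/CO[Si](C)(C)C(C)(C)C | intermediate
5 | 2-[(E)-5-(tert-butyldimethylsilyloxy)pent-3-en-1-ynyl]-5-oxocyclopent-1-ene-1-carbaldehyde | O=CC1=C(C#C/C=C/CO[Si](C)(C)C(C)(C)C)CCC1=O | intermediate
6 | 1-methoxy-3-[(E)-3-(tert-butyldimethylsilyloxy)prop-1-enyl]-5,6-dihydro-1H-cyclopenta[c]pyran-7-one, racemic at C1 | COC1OC(/C=C/CO[Si](C)(C)C(C)(C)C)=CC2=C1C(=O)CC2 | intermediate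
7 | 6-acetyl derivative of 6 (β-diketone, C1 and C6 undefined) | COC1OC(/C=C/CO[Si](C)(C)C(C)(C)C)=CC2=C1C(=O)C(C(C)=O)C2 | intermediate
8 | (6S)-6-acetyl-6-hydroxy derivative of 6, both C1 epimers | COC1OC(/C=C/CO[Si](C)(C)C(C)(C)C)=CC2=C1C(=O)[C@@](O)(C(C)=O)C2 | intermediate
9 | (6S)-6-acetyl-6-hydroxy-3-[(E)-3-(tert-butyldimethylsilyloxy)prop-1-enyl]cyclopenta[c]pyran-7(6H)-one | CC(=O)[C@@]1(O)C=C2C=C(/C=C/CO[Si](C)(C)C(C)(C)C)OC=C2C1=O | intermediate
10 | (7R)-7-hydroxy-7-methyl-3-[(E)-3-(tert-butyldimethylsilyloxy)prop-1-enyl]-6H-isochromene-6,8(7H)-dione | O[C@]1(C)C(=O)C=C2C=C(/C=C/CO[Si](C)(C)C(C)(C)C)OC=C2C1=O | intermediate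
11 | orsellinic acid | Cc1cc(O)cc(O)c1C(=O)O | starting material
12 | tert-butyldimethylsilyl 2,4-bis(tert-butyldimethylsilyloxy)-6-methylbenzoate | Cc1cc(O[Si](C)(C)C(C)(C)C)cc(O[Si](C)(C)C(C)(C)C)c1C(=O)O[Si](C)(C)C(C)(C)C | intermediate
13 | 2,4-bis(tert-butyldimethylsilyloxy)-6-methylbenzoic acid | Cc1cc(O[Si](C)(C)C(C)(C)C)cc(O[Si](C)(C)C(C)(C)C)c1C(=O)O | intermediate
14 | 2,4-bis(tert-butyldimethylsilyloxy)-6-methylbenzoyl chloride | Cc1cc(O[Si](C)(C)C(C)(C)C)cc(O[Si](C)(C)C(C)(C)C)c1C(=O)Cl | intermediate
15 | trisilylated (7R)-ester | Cc1cc(O[Si](C)(C)C(C)(C)C)cc(O[Si](C)(C)C(C)(C)C)c1C(=O)O[C@]1(C)C(=O)C=C2C=C(/C=C/CO[Si](C)(C)C(C)(C)C)OC=C2C1=O | intermediate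
16 | (7R)-allylic alcohol with free phenols | Cc1cc(O)cc(O)c1C(=O)O[C@]1(C)C(=O)C=C2C=C(/C=C/CO)OC=C2C1=O | intermediate
17 | CNP0200982.1, (7R)-enal | Cc1cc(O)cc(O)c1C(=O)O[C@]1(C)C(=O)C=C2C=C(/C=C/C=O)OC=C2C1=O | target

Total step count: 11. Longest linear sequence: 9 steps (1, 3, 4, 5, 6, 7, 9, 10, 11; equally long from step 2).

Steps most likely to fail

**Step 7.**
- What may go wrong: part of the material may react through the unchelated rotamer, which erodes the chirality transfer from C6 to C7. The vinyl carbon C5 may migrate instead of C8. The acetyl group may be lost by retro-Claisen cleavage. The pyrylium/methylenepyran pair may oligomerise.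
- Fallback (sets out from 5, comes back at 10): the ring enlargement is moved in front of the closure of ring B, so that no pyrylium ion can form. Aldehyde 5 is protected with HC(OMe)3 and pyridinium tosylate in MeOH as the dimethyl acetal F1. α′-Acetylation as in step 5 gives the monocyclic β-diketone F2, and the hydroxylation of step 6 gives the monocyclic (S)-ketol F3. Sc(OTf)3 in moist MeCN frees the aldehyde and drives the same chelate-controlled acyl shift, now pulled by the acidity of the product, the formyl alkynyl vinylogous acid F4. CuI and iPr2NEt in CH2Cl2 then close ring B by 6-endo-dig cycloisomerisation of the hydroxymethylene tautomer, the established closure of such vinylogous acids, and give 10.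

**Step 6.**
- What may go wrong: facial selectivity on a β-diketone may be lower than on β-keto esters. The Lewis acidic catalyst may ionise the acetal. The ketol may begin to rearrange without control.
- Fallback (sets out from 7, comes back at 8): oxygen is delivered by an O-selective nitroso aldol reaction under Brønsted acid organocatalysis instead of by oxidation of a metal-bound enolate. Diketone 7, nitrosobenzene and a chiral 3,3'-bis(2,4,6-triisopropylphenyl)-BINOL phosphoric acid in benzene give the (S)-anilinooxy diketone F5. Its N-O bond is cleaved with zinc dust and aqueous NH4Cl in THF to give 8.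

**Step 9.**
- What may go wrong: acylation may be too slow, because a tertiary, electron-poor alcohol meets a doubly ortho-substituted aroyl chloride. Slow attack of the amine bases on the pyran ring may then take over.
- Fallback (sets out from 10, comes back at 16): the aromatic ring is built on the ester oxygen instead of being brought in. The lithium dienolate of commercial 2,2,6-trimethyl-4H-1,3-dioxin-4-one is acetoacetylated with diketene to the diketo-dioxinone F6. Thermolysis of F6 in toluene at 110 °C releases an unhindered acylketene that is trapped by 10 as the trioxooctanoate ester F7. Et3N and then AcOH bring about the biomimetic aldol aromatisation to the free orsellinate F8. HF·pyridine as in step 10 removes the remaining silyl ether to give 16.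

Further compounds
F1 | step 7 | 2-(dimethoxymethyl)-3-[(E)-5-(tert-butyldimethylsilyloxy)pent-3-en-1-ynyl]cyclopent-2-en-1-one | COC(OC)C1=C(C#C/C=C/CO[Si](C)(C)C(C)(C)C)CCC1=O
F2 | step 7 | 5-acetyl derivative of F1 | COC(OC)C1=C(C#C/C=C/CO[Si](C)(C)C(C)(C)C)CC(C(C)=O)C1=O
F3 | step 7 | (5S)-5-acetyl-5-hydroxy derivative of F1 | COC(OC)C1=C(C#C/C=C/CO[Si](C)(C)C(C)(C)C)C[C@](O)(C(C)=O)C1=O
F4 | step 7 | (5R)-4,5-dihydroxy-5-methyl-6-oxo-2-[(E)-5-(tert-butyldimethylsilyloxy)pent-3-en-1-ynyl]cyclohexa-1,3-diene-1-carbaldehyde | O[C@]1(C)C(O)=CC(C#C/C=C/CO[Si](C)(C)C(C)(C)C)=C(C=O)C1=O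
F5 | step 6 | (6S)-6-acetyl-6-(anilinooxy) derivative of 6 | COC1OC(/C=C/CO[Si](C)(C)C(C)(C)C)=CC2=C1C(=O)[C@@](ONc1ccccc1)(C(C)=O)C2
F6 | step 9 | 6-(2,4-dioxopentyl)-2,2-dimethyl-4H-1,3-dioxin-4-one | CC(=O)CC(=O)CC1=CC(=O)OC(C)(C)O1
F7 | step 9 | 3,5,7-trioxooctanoate of 10 | CC(=O)CC(=O)CC(=O)CC(=O)O[C@]1(C)C(=O)C=C2C=C(/C=C/CO[Si](C)(C)C(C)(C)C)OC=C2C1=O
F8 | step 9 | orsellinate of 10 with free phenols | Cc1cc(O)cc(O)c1C(=O)O[C@]1(C)C(=O)C=C2C=C(/C=C/CO[Si](C)(C)C(C)(C)C)OC=C2C1=O
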